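in all of them: starting material 0.37 M

|  | reagent | second substrate | catalyst | remark | time |
|---|---|---|---|---|---|
| north | 1.1 equiv | 0.20 equiv | 0.025 mol% | run made earlier |  |
| north-east | 1.1 equiv | 0.20 equiv | 0.1 mol% | run made earlier |  |
| south-east | 0.55 equiv | 0.20 equiv | 0.05 mol% | run made earlier |  |
| red | 1.10 equiv | 0.200 equiv | 0.05 mol% |  | 3.0 min |
| grey | 1.10 equiv | 0.200 equiv | 0.05 mol% |  | 6.0 min |
| blue | 1.10 equiv | 0.200 equiv | 0.05 mol% |  | 12 min |

| run | time / min | starting material / % | isomer of the product / % | target / % |
|---|---|---|---|---|
| north | 0.200 | 76.8 | 7.5 | 16.3 |
| north | 0.333 | 66.0 | 13.3 | 20.1 |
| north | 0.500 | 57.0 | 20.5 | 22.1 |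
| north | 0.833 | 44.8 | 29.7 | 25.9 |
| north | 1.33 | 34.6 | 36.4 | 29.8 |
| north | 2.50 | 23.1 | 44.2 | 33.7 |
| north-east | 0.417 | 30.6 | 40.1 | 30.5 |
| north-east | 0.833 | 19.3 | 47.2 | 34.2 |
| north-east | 1.33 | 14.2 | 49.7 | 35.3 |
| north-east | 1.50 | 13.9 | 49.7 | 36.7 |
| north-east | 2.00 | 11.0 | 51.1 | 37.5 |
| north-east | 2.50 | 10.3 | 51.8 | 37.9 |
| south-east | 0.200 | 79.1 | 8.8 | 11.6 |
| south-east | 0.667 | 61.9 | 20.9 | 16.8 |
| south-east | 1.00 | 57.3 | 23.8 | 18.5 |
| south-east | 1.50 | 54.9 | 25.8 | 19.5 |
| south-east | 2.50 | 53.1 | 26.7 | 20.8 |

(standard deviation of a reading: 0.5 percentage points)

- which of these there is most of at the end, counted by the starting material in it, red (starting material / target / isomer of the product)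
- which of these there is most of at the end, counted by the starting material in it, grey (starting material / target / isomer of the product)
- which of these there is most of at the end, counted by the starting material in it, blue (starting material / target / isomer of the product)
- the largest of these amounts at the end, in percent of the starting material charged, red
- the largest of these amounts at the end, in percent of the starting material charged, grey
- the largest of these amounts at the end, in percent of the starting material charged, blue



Starting material is conserved here: it stands as itself, as target or as isomer of the product, and the last north-east reading sums to 100%. So the isomer at the end is the amount reacted times the share of it that stands as isomer. We read that share, isomer over isomer plus target, as 57.7% at the last north-east reading, and one reading earlier it was 57.7%. The amount reacted comes from the south-east run, which had half the reagent and flattens near 53.1% starting material. By that last reading, each equivalent of reagent charged there had removed 0.853 of the starting material charged. The product of these two readings is the isomer allowance, the isomer obtainable per equivalent of reagent: 0.492.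

For 1.10 equiv of reagent, our ceiling is 54.2%, provided a larger charge buys no more per equivalent. For the floor we use a clock, time times catalyst loading, since north and north-east overlay on it. On that clock red at its end stands level with north-east at 1.50 min, so we take the reading there, 49.7% isomer, as our estimate for red. Grey and blue have run further than the last north-east reading, so their floor is 51.8%, within a scatter of 0.5 percentage points.

The forecast says “Isomer stays largest throughout” and gives 50% for red, 52.5% for grey and 53.5% for blue. Its values for grey and blue lie inside our bracket, and its value for red lies close to our reading.

The flask gives isomer of the product as the largest amount in red, grey and blue, at 50.2%, 52.4% and 53.2%, so the forecast is right on each question, and blue stays under the ceiling.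

    starting material + reagent + catalyst → catalyst + target (k = 693 /M²/s)
    second substrate + reagent + catalyst → catalyst + second product (k = 623 /M²/s)
    target + catalyst ⇌ isomer of the product + catalyst, rate k3*[catalyst]*[target] forward; the back reaction follows from the equilibrium constant (K = 1.38, k = 816 /M/s)

The back reaction of isomer to target is the main reason red ends at 50.2%: without it, red reaches 86.4%. The forecast's ranking was made for red, grey and blue; the order turns over in a neighbour flask, red with 0.440 equiv of reagent, the limiting reagent there. The allowance gives 21.6% isomer, and the south-east removal per equivalent leaves 62.5% starting material. The computed flask holds 21.5% and 62.9%, with starting material the largest and reagent down to 0.108%.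

(The readings come from a simulation for an exercise; noise was put on by code.)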